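Late in the ash run the product total gains 4.4 percentage points in the last 5.00 min, so you should ask what slows a rate, and by how much.

in all of them: left-handed substrate 0.80 M; right-handed substrate 0.80 M
- oak: coupling partner 2 equiv; free catalyst 8 mol%; run made earlier
- ash: coupling partner 2 equiv; free catalyst 18 mol%; run made earlier
- flask: coupling partner 2.00 equiv; free catalyst 12 mol%; time 15 min

| run | time / min | left-handed product / % | right-handed product / % |
|---|---|---|---|
| oak | 3.00 | 18.3 | 11.3 |
| oak | 6.00 | 27.3 | 17.1 |
| oak | 10.0 | 35.1 | 22.0 |
| oak | 12.0 | 38.0 | 24.0 |
| oak | 15.0 | 40.8 | 25.3 |
| oak | 20.0 | 44.6 | 28.0 |
| ash | 1.33 | 17.8 | 11.2 |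
| ash | 4.00 | 33.4 | 21.5 |
| ash | 6.00 | 39.1 | 25.1 |
| ash | 10.0 | 45.8 | 28.7 |
| ash | 15.0 | 49.7 | 31.7 |
| ash | 20.0 | 52.3 | 33.5 |

(readings scatter by 0.3 percentage points)

- free catalyst is single-handed; left-handed substrate and right-handed substrate are mirror images of each other, charged as a racemate, each of them at the stated concentration
- the numbers in the tables scatter with a standard deviation of 0.3 percentage points
- on the list of suspects stand: coupling partner + free catalyst + left-handed substrate -> free catalyst + left-handed product; coupling partner + free catalyst + right-handed substrate -> free catalyst + right-handed product; left-handed substrate <-> right-handed substrate; free catalyst -> spent catalyst; coupling partner <-> dormant form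
- an excess is the difference of the two amounts in percent of their sum
- an excess is below zero if the other one leads

1. left-handed product and right-handed product together, in percent of the left-handed substrate and right-handed substrate charged together, at 15 min
2. excess of left-handed product over right-handed product in the product at 15 min
3. whether the exchange between left-handed substrate and right-handed substrate keeps pace with the reaction: how far the product's excess at 15 min gets from its value without exchange to its value with instant exchange (above 80% keeps pace, below 20% hardly takes part, else lags behind)

Two equivalents of coupling partner on the left-handed substrate make one on both substrates together. So when a share x has reacted, the substrates stand at 1 − x of their charge, and so does the coupling partner, counted with its dormant form. Take the rate from the listed steps, proportional to c(free catalyst) · c(coupling partner) · c(substrate). With loading m, you get two slowing factors of 1 − x, which is second order in what is left: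

dx/dt = κ m (1 − x)², so x/(1 − x) = κ m t

I call κ the loading constant, the starting rate per unit of loading. The last oak reading, x = 72.6%, gives:

κ = 1.66 min⁻¹

Ash reads 1.66 min⁻¹ at 6.00 min and 1.62 min⁻¹ at 15.0 min, so a third factor, for catalyst loss, reads 0.976, and I drop it.

For this flask, the reckoned starting rate is 0.199 min⁻¹. Unslowed, that would make 2.98 charges by 15 min. Put the answer back in: the mean rate is the starting rate times (1 − x), so

x = 2.98 · (1 − x), which gives x = 74.9%

By this reckoning the flask averages a quarter of its starting rate and ends at 0.0630 of it.

In ash, left-handed product reaches 52.3%, more than the half charged as left-handed substrate, so exchange runs. The excess there reads 23.0% at 10.0 min, against 22.8% at 1.33 min. Ash at 10.0 min has the same loading times time as this flask at 15 min, so I take the ash value at 10.0 min for this flask. Since the ash excess holds level while the ash product total grows from 29.0% to 74.5%, I say exchange keeps pace.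

The forecast, finding “no visible catalyst death”, gives 74.7%, close to my figure, with excess 22.9%, and says exchange keeps pace.

The flask gives 75.0% with excess 22.8%, and the exchange goes 91% of the way, so it keeps pace.

    coupling partner + free catalyst + left-handed substrate → free catalyst + left-handed product (k = 0.0463 M⁻² s⁻¹)
    coupling partner + free catalyst + right-handed substrate → free catalyst + right-handed product (k = 0.0284 M⁻² s⁻¹)
    left-handed substrate ⇌ right-handed substrate (k = 0.0182 s⁻¹)
    free catalyst → spent catalyst (k = 3.66 × 10⁻⁵ s⁻¹)
    coupling partner ⇌ dormant form (K = 0.686, k = 0.0510 s⁻¹)

Now take a neighbouring flask, charged with 20 mol% of free catalyst, all else as in the recipe. The same κ gives κ m t = 4.97, so x = 83.2%. That neighbouring flask gives 83.3%, with excess 22.2% and 17% of the charged left-handed substrate still there.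

The earlier runs and the new flask come from a simulation for substances that don't exist, and the scatter is random.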